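**Retrosynthetic overview**

1. Target 31 ⇐ bis-TBS ether 30 ⇐ acylation of epoxy alcohol 29 with aroyl chloride 26 ⇐ OH-directed epoxidation of cycloheptene 28 ⇐ RCM of diene 27 (seven-membered ring closed late, epoxide after it).
2. 27 ⇐ C6–C7 bond: chelation-controlled addition of the (Z)-γ-silyloxyallylstannane 20 to the cyclopentane β-hydroxy aldehyde 16 (sets C6 and C7).
3. 16 ⇐ glycol cleavage of an anti-aldol adduct of enol silane 5 with O-TBS-lactaldehyde 9 (traceless controller for C5), after i-Pr addition to the ketone (C4).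
4. 5 ⇐ Cu-catalysed asymmetric conjugate methylation of 3-allylcyclopentenone 3 (C1 quaternary centre); the five-membered ring comes from 3-methoxycyclopentenone 1.
5. Ring order: cyclopentane (bought) → cycloheptene (RCM) → epoxide.

Assumption: positions use daucane numbering (C1 = CH3-bearing ring-fusion carbon, C2/C3 = ring CH2, C4 = i-Pr carbinol, C5 = ring-fusion CH, C6 = ester carbon, C7 = free carbinol, C8/C9 = epoxide with CH3 on C8, C10 = CH2); the target is then (1R,4R,5S,6R,7S,8R,9S).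

**Route**

Step 1
Reactants: 1 3-methoxycyclopent-2-en-1-one
Product: 3 3-(prop-2-en-1-yl)cyclopent-2-en-1-one, via tertiary allylic alcohol 2 (not isolated)
Conditions: allylMgBr, THF, −78 → 0 °C; then 1 M HCl, 0 °C
Reagents that add atoms: allylmagnesium bromide, C=CC[Mg]Br; water, O
Why: Stork–Danheiser-type 1,2-addition to the vinylogous ester, then acid hydrolysis with loss of the tertiary hydroxyl, transposes the carbonyl and gives the β-allyl enone; no stereocentre is formed.

Step 2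
Reactants: 3 3-(prop-2-en-1-yl)cyclopent-2-en-1-one
Product: 5 (R)-trimethyl{[3-methyl-3-(prop-2-en-1-yl)cyclopent-1-en-1-yl]oxy}silane, via dimethylaluminium enolate 4 (not isolated)
Conditions: Me3Al, Cu(OTf)2 (5 mol %), chiral sulfonate-NHC·Ag complex (2.5 mol %), THF, −78 °C; then TMSOTf, −78 → 0 °C
Reagents that add atoms: trimethylaluminium, C[Al](C)C; trimethylsilyl trifluoromethanesulfonate, C[Si](C)(C)OS(=O)(=O)C(F)(F)F
Why: Cu-catalysed enantioselective conjugate addition builds the C1 quaternary centre (R, set by the ligand antipode), and O-silylation of the aluminium enolate fixes the enolate regiochemistry towards the future C5.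

Step 3
Reactants: 6 ethyl 2-hydroxypropanoate
Product: 7 ethyl 2-[(tert-butyldimethylsilyl)oxy]propanoate
Conditions: TBSCl, imidazole, DMF, rt
Reagents that add atoms: tert-butyldimethylsilyl chloride, CC(C)(C)[Si](C)(C)Cl
Why: Standard O-silylation; the lactate stereocentre is not touched.

Step 4
Reactants: 7 ethyl 2-[(tert-butyldimethylsilyl)oxy]propanoate
Product: 9 2-[(tert-butyldimethylsilyl)oxy]propanal, via aluminium hemiacetal 8 (not isolated)
Conditions: DIBAL-H, CH2Cl2, −78 °C; MeOH, aq. Rochelle salt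
Reagents that add atoms: none
Why: Low-temperature DIBAL half-reduction stops at the tetrahedral aluminium hemiacetal, which releases the configurationally intact α-silyloxy aldehyde on work-up.

Step 5
Reactants: 5 (R)-trimethyl{[3-methyl-3-(prop-2-en-1-yl)cyclopent-1-en-1-yl]oxy}silane; 9 2-[(tert-butyldimethylsilyl)oxy]propanal (enantiomer chosen for the C5 configuration of 13)
Product: 13 (2S,3R)-2-[(1R)-2-(tert-butyldimethylsilyloxy)-1-hydroxypropyl]-3-methyl-3-(prop-2-en-1-yl)cyclopentan-1-one, via lithium enolate 10 (not isolated), via dicyclohexylboron enolate 11 (not isolated), via boron aldolate 12 (not isolated)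
Conditions: MeLi, THF, 0 °C; (c-C6H11)2BCl, −78 °C; 9, −78 → −30 °C; then pH 7 buffer, MeOH, 30% H2O2, 0 °C
Reagents that add atoms: none
Why: Boron aldol through a closed Zimmerman–Traxler transition state: the ring-locked E-enolate gives the anti adduct and the α-silyloxy aldehyde reacts on its Felkin–Anh/Cornforth face, which, with 9 of the appropriate handedness, forces the aldehyde onto the enolate face opposite the allyl group (matched with the weak substrate bias) and sets C5 as S.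

Step 6
Reactants: 13 (2S,3R)-2-[(1R)-2-(tert-butyldimethylsilyloxy)-1-hydroxypropyl]-3-methyl-3-(prop-2-en-1-yl)cyclopentan-1-one
Product: 14 (1R,2S,3R)-2-[(1R)-2-(tert-butyldimethylsilyloxy)-1-hydroxypropyl]-3-methyl-1-(propan-2-yl)-3-(prop-2-en-1-yl)cyclopentan-1-ol
Conditions: i-PrMgCl·LiCl (3.5 equiv), LaCl3·2LiCl, THF, −20 → 0 °C; aq. NH4Cl
Reagents that add atoms: isopropylmagnesium chloride, CC(C)[Mg]Cl
Why: Lanthanide-mediated Grignard 1,2-addition (suppresses enolisation and β-hydride reduction) occurs on the ketone face opposite the C5 side chain, giving the C4 carbinol with OH cis to the side chain (R).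

Step 7
Reactants: 14 (1R,2S,3R)-2-[(1R)-2-(tert-butyldimethylsilyloxy)-1-hydroxypropyl]-3-methyl-1-(propan-2-yl)-3-(prop-2-en-1-yl)cyclopentan-1-ol
Product: 15 (1R)-1-[(1S,2R,5R)-2-hydroxy-5-methyl-2-(propan-2-yl)-5-(prop-2-en-1-yl)cyclopentyl]propane-1,2-diol
Conditions: TBAF, THF, rt
Reagents that add atoms: none
Why: Fluoride-mediated desilylation frees the 1,2-diol needed for cleavage; no stereocentre changes.

Step 8
Reactants: 15 (1R)-1-[(1S,2R,5R)-2-hydroxy-5-methyl-2-(propan-2-yl)-5-(prop-2-en-1-yl)cyclopentyl]propane-1,2-diol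
Product: 16 (1R,2R,5R)-2-hydroxy-5-methyl-2-(propan-2-yl)-5-(prop-2-en-1-yl)cyclopentane-1-carbaldehyde
Conditions: NaIO4, THF/pH 7 buffer, 0 °C
Reagents that add atoms: none
Why: Malaprade glycol cleavage removes the lactaldehyde-derived controller carbons and leaves C6 as the aldehyde; C5 keeps its configuration, which is also the thermodynamically preferred one (CHO trans to isopropyl and allyl).

Step 9
Reactants: 17 2-methylprop-2-en-1-ol
Product: 18 tert-butyldimethyl[(2-methylprop-2-en-1-yl)oxy]silane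
Conditions: TBSCl, imidazole, CH2Cl2, rt
Reagents that add atoms: tert-butyldimethylsilyl chloride, CC(C)(C)[Si](C)(C)Cl
Why: Standard O-silylation of a primary allylic alcohol.

Step 10
Reactants: 18 tert-butyldimethyl[(2-methylprop-2-en-1-yl)oxy]silane
Product: 20 (Z)-tributyl[3-(tert-butyldimethylsilyloxy)-2-methylprop-2-en-1-yl]stannane, via lithiated allyl silyl ether 19 (not isolated)
Conditions: s-BuLi, THF, −78 °C; then Bu3SnCl, −78 °C
Reagents that add atoms: tributyltin chloride, CCCC[Sn](Cl)(CCCC)CCCC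
Why: α-Deprotonation gives the O-coordinated (Z)-oxyallyl anion, which the soft tin electrophile captures at the γ-terminus (metalation/γ-stannylation) to give the Z enol ether.

Step 11
Reactants: 21 4-bromophenol
Product: 22 (4-bromophenoxy)(tert-butyl)dimethylsilane
Conditions: TBSCl, imidazole, DMF, rt
Reagents that add atoms: tert-butyldimethylsilyl chloride, CC(C)(C)[Si](C)(C)Cl
Why: Standard phenol silylation.

Step 12
Reactants: 22 (4-bromophenoxy)(tert-butyl)dimethylsilane
Product: 25 4-[(tert-butyldimethylsilyl)oxy]benzoic acid, via aryllithium 23 (not isolated), via lithium carboxylate 24 (not isolated)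
Conditions: n-BuLi, THF, −78 °C; CO2; then 1 M HCl to pH 3
Reagents that add atoms: carbon dioxide, O=C=O
Why: Bromine–lithium exchange followed by carboxylation of the aryllithium; the para silyl ether is stable at −78 °C.

Step 13
Reactants: 25 4-[(tert-butyldimethylsilyl)oxy]benzoic acid
Product: 26 4-[(tert-butyldimethylsilyl)oxy]benzoyl chloride
Conditions: (COCl)2, DMF (cat.), CH2Cl2, 0 °C → rt
Reagents that add atoms: oxalyl chloride, O=C(Cl)C(Cl)=O
Why: Vilsmeier-catalysed acid chloride formation; the aryl silyl ether tolerates these conditions.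

Step 14
Reactants: 16 (1R,2R,5R)-2-hydroxy-5-methyl-2-(propan-2-yl)-5-(prop-2-en-1-yl)cyclopentane-1-carbaldehyde; 20 (Z)-tributyl[3-(tert-butyldimethylsilyloxy)-2-methylprop-2-en-1-yl]stannane
Product: 27 (1R,2S,3R)-2-[(1R,2R)-2-(tert-butyldimethylsilyloxy)-1-hydroxy-3-methylbut-3-en-1-yl]-3-methyl-1-(propan-2-yl)-3-(prop-2-en-1-yl)cyclopentan-1-ol
Conditions: MgBr2·OEt2 (3 equiv), CH2Cl2, −78 → −20 °C
Reagents that add atoms: none
Why: Lewis-acid-promoted SE2′ addition of a γ-silyloxyallylstannane to the Mg chelate of the β-hydroxy aldehyde: attack on the exposed face anti to C1 sets C6 (R), and the antiperiplanar open transition state of the Z enol ether gives the 6,7-syn diol monosilyl ether (C7).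

Step 15
Reactants: 27 (1R,2S,3R)-2-[(1R,2R)-2-(tert-butyldimethylsilyloxy)-1-hydroxy-3-methylbut-3-en-1-yl]-3-methyl-1-(propan-2-yl)-3-(prop-2-en-1-yl)cyclopentan-1-ol
Product: 28 (1R,4R,5S,6R,7R)-7-(tert-butyldimethylsilyloxy)dauc-8-ene-4,6-diol
Conditions: Grubbs II (10 mol %), toluene (2 mM), 80 °C
Reagents that add atoms: none
Why: Ring-closing metathesis between the allyl and isopropenyl groups closes the trans-fused cycloheptene as the trisubstituted C8=C9 alkene; no stereocentre is formed.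

Step 16
Reactants: 28 (1R,4R,5S,6R,7R)-7-(tert-butyldimethylsilyloxy)dauc-8-ene-4,6-diol
Product: 29 (1R,4R,5S,6R,7S,8S,9S)-7-(tert-butyldimethylsilyloxy)-8,9-epoxydaucane-4,6-diol
Conditions: VO(acac)2 (10 mol %), t-BuOOH, CH2Cl2, 0 °C → rt
Reagents that add atoms: tert-butyl hydroperoxide, CC(C)(C)OO
Why: Vanadium-catalysed hydroxyl-directed epoxidation: the homoallylic C6-OH delivers the peroxide to its own face, which is also the face opposite the C7-OTBS and the C1 methyl, setting C8 and C9.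

Step 17
Reactants: 29 (1R,4R,5S,6R,7S,8S,9S)-7-(tert-butyldimethylsilyloxy)-8,9-epoxydaucane-4,6-diol; 26 4-[(tert-butyldimethylsilyl)oxy]benzoyl chloride
Product: 30 (1R,4R,5S,6R,7S,8S,9S)-7-(tert-butyldimethylsilyloxy)-8,9-epoxy-4-hydroxydaucan-6-yl 4-[(tert-butyldimethylsilyl)oxy]benzoate
Conditions: DMAP, Et3N, CH2Cl2, 0 → 40 °C
Reagents that add atoms: none
Why: DMAP-catalysed acyl transfer esterifies the only secondary hydroxyl (C6); the tertiary C4-OH does not react and the epoxide is stable to these conditions.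

Step 18
Reactants: 30 (1R,4R,5S,6R,7S,8S,9S)-7-(tert-butyldimethylsilyloxy)-8,9-epoxy-4-hydroxydaucan-6-yl 4-[(tert-butyldimethylsilyl)oxy]benzoate
Product: 31 (1R,4R,5S,6R,7S,8R,9S)-8,9-epoxy-4,7-dihydroxydaucan-6-yl 4-hydroxybenzoate (CNP0290052.1)
Conditions: TBAF/AcOH (1:1), THF, 0 → 35 °C
Reagents that add atoms: none
Why: Acetic-acid-buffered fluoride desilylation removes the aryl and the C7 silyl ethers while avoiding base-induced 6→7 acyl migration and acid-induced epoxide opening.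

**Compound list**

1 | 3-methoxycyclopent-2-en-1-one | COC1=CC(=O)CC1 | starting material
2 | 3-methoxy-1-(prop-2-en-1-yl)cyclopent-2-en-1-ol (racemic, formed as its bromomagnesium alkoxide) | COC1=CC(O)(CC=C)CC1 | intermediate
3 | 3-(prop-2-en-1-yl)cyclopent-2-en-1-one | O=C1C=C(CC=C)CC1 | intermediate
4 | dimethylaluminium enolate of (R)-3-methyl-3-(prop-2-en-1-yl)cyclopentanone (O–AlMe2 on C1, C1=C2) | C[Al](C)OC1=C[C@@](C)(CC=C)CC1 | intermediate
5 | (R)-trimethyl{[3-methyl-3-(prop-2-en-1-yl)cyclopent-1-en-1-yl]oxy}silane | C[Si](C)(C)OC1=C[C@@](C)(CC=C)CC1 | intermediate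
6 | ethyl 2-hydroxypropanoate (ethyl lactate, one enantiomer; the SMILES of 6–9, 12–15, F1 and F2 omit the configuration of the lactate stereocentre) | CCOC(=O)C(C)O | starting material
7 | ethyl 2-[(tert-butyldimethylsilyl)oxy]propanoate | CCOC(=O)C(C)O[Si](C)(C)C(C)(C)C | intermediate
8 | diisobutylaluminium hemiacetal of 9 [2-(tert-butyldimethylsilyloxy)-1-ethoxypropoxy]diisobutylalumane, epimers at C1 | CCOC(O[Al](CC(C)C)CC(C)C)C(C)O[Si](C)(C)C(C)(C)C | intermediate
9 | 2-[(tert-butyldimethylsilyl)oxy]propanal | O=CC(C)O[Si](C)(C)C(C)(C)C | intermediate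
10 | lithium enolate of (R)-3-methyl-3-(prop-2-en-1-yl)cyclopentanone (C1=C2) | [Li]OC1=C[C@@](C)(CC=C)CC1 | intermediate
11 | dicyclohexyl{[(R)-3-methyl-3-(prop-2-en-1-yl)cyclopent-1-en-1-yl]oxy}borane | C1CCC(CC1)B(OC2=C[C@@](C)(CC=C)CC2)C3CCCCC3 | intermediate
12 | O-dicyclohexylboryl aldolate of 13 | O=C1CC[C@](C)(CC=C)[C@H]1[C@@H](OB(C2CCCCC2)C3CCCCC3)C(C)O[Si](C)(C)C(C)(C)C | intermediate
13 | (2S,3R)-2-[(1R)-2-(tert-butyldimethylsilyloxy)-1-hydroxypropyl]-3-methyl-3-(prop-2-en-1-yl)cyclopentan-1-one | O=C1CC[C@](C)(CC=C)[C@H]1[C@@H](O)C(C)O[Si](C)(C)C(C)(C)C | intermediate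
14 | (1R,2S,3R)-2-[(1R)-2-(tert-butyldimethylsilyloxy)-1-hydroxypropyl]-3-methyl-1-(propan-2-yl)-3-(prop-2-en-1-yl)cyclopentan-1-ol | CC(C)[C@]1(O)CC[C@](C)(CC=C)[C@H]1[C@@H](O)C(C)O[Si](C)(C)C(C)(C)C | intermediate
15 | (1R)-1-[(1S,2R,5R)-2-hydroxy-5-methyl-2-(propan-2-yl)-5-(prop-2-en-1-yl)cyclopentyl]propane-1,2-diol | CC(C)[C@]1(O)CC[C@](C)(CC=C)[C@H]1[C@@H](O)C(C)O | intermediate
16 | (1R,2R,5R)-2-hydroxy-5-methyl-2-(propan-2-yl)-5-(prop-2-en-1-yl)cyclopentane-1-carbaldehyde | CC(C)[C@]1(O)CC[C@](C)(CC=C)[C@H]1C=O | intermediate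
17 | 2-methylprop-2-en-1-ol | C=C(C)CO | starting material
18 | tert-butyldimethyl[(2-methylprop-2-en-1-yl)oxy]silane | C=C(C)CO[Si](C)(C)C(C)(C)C | intermediate
19 | [1-(tert-butyldimethylsilyloxy)-2-methylprop-2-en-1-yl]lithium (oxyallyl anion, drawn as the α-lithio form) | [Li]C(O[Si](C)(C)C(C)(C)C)C(C)=C | intermediate
20 | (Z)-tributyl[3-(tert-butyldimethylsilyloxy)-2-methylprop-2-en-1-yl]stannane | CCCC[Sn](CCCC)(CCCC)C/C(C)=C\O[Si](C)(C)C(C)(C)C | intermediate
21 | 4-bromophenol | Oc1ccc(Br)cc1 | starting material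
22 | (4-bromophenoxy)(tert-butyl)dimethylsilane | CC(C)(C)[Si](C)(C)Oc1ccc(Br)cc1 | intermediate
23 | {4-[(tert-butyldimethylsilyl)oxy]phenyl}lithium | [Li]c1ccc(O[Si](C)(C)C(C)(C)C)cc1 | intermediate
24 | lithium 4-[(tert-butyldimethylsilyl)oxy]benzoate | [Li]OC(=O)c1ccc(O[Si](C)(C)C(C)(C)C)cc1 | intermediate
25 | 4-[(tert-butyldimethylsilyl)oxy]benzoic acid | OC(=O)c1ccc(O[Si](C)(C)C(C)(C)C)cc1 | intermediate
26 | 4-[(tert-butyldimethylsilyl)oxy]benzoyl chloride | ClC(=O)c1ccc(O[Si](C)(C)C(C)(C)C)cc1 | intermediate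
27 | (1R,2S,3R)-2-[(1R,2R)-2-(tert-butyldimethylsilyloxy)-1-hydroxy-3-methylbut-3-en-1-yl]-3-methyl-1-(propan-2-yl)-3-(prop-2-en-1-yl)cyclopentan-1-ol | CC(C)[C@]1(O)CC[C@](C)(CC=C)[C@H]1[C@@H](O)[C@H](O[Si](C)(C)C(C)(C)C)C(C)=C | intermediate
28 | (1R,4R,5S,6R,7R)-7-(tert-butyldimethylsilyloxy)dauc-8-ene-4,6-diol (trans-fused bicyclo[5.3.0]decene) | CC(C)[C@]1(O)CC[C@]2(C)CC=C(C)[C@@H](O[Si](C)(C)C(C)(C)C)[C@H](O)[C@H]21 | intermediate
29 | (1R,4R,5S,6R,7S,8S,9S)-7-(tert-butyldimethylsilyloxy)-8,9-epoxydaucane-4,6-diol (epoxide on the face of 6-OH) | CC(C)[C@]1(O)CC[C@]2(C)C[C@@H]3O[C@]3(C)[C@@H](O[Si](C)(C)C(C)(C)C)[C@H](O)[C@H]21 | intermediate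
30 | (1R,4R,5S,6R,7S,8S,9S)-7-(tert-butyldimethylsilyloxy)-8,9-epoxy-4-hydroxydaucan-6-yl 4-[(tert-butyldimethylsilyl)oxy]benzoate (bis-TBS ether of 31) | CC(C)[C@]1(O)CC[C@]2(C)C[C@@H]3O[C@]3(C)[C@@H](O[Si](C)(C)C(C)(C)C)[C@H](OC(=O)c3ccc(O[Si](C)(C)C(C)(C)C)cc3)[C@H]21 | intermediate
31 | (1R,4R,5S,6R,7S,8R,9S)-8,9-epoxy-4,7-dihydroxydaucan-6-yl 4-hydroxybenzoate (CNP0290052.1) | CC(C)[C@]1(O)CC[C@]2(C)C[C@@H]3O[C@]3(C)[C@@H](O)[C@H](OC(=O)c3ccc(O)cc3)[C@H]21 | target

**Step count and risks**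

Total step count: 18. Longest linear sequence: 11 steps (1, 2, 5, 6, 7, 8, 14, 15, 16, 17, 18); the lactaldehyde (3, 4), stannane (9, 10) and aroyl chloride (11–13) branches run in parallel.

Steps most likely to fail:

Step 6 (i-Pr addition to a hindered, enolisable β-hydroxy ketone; retro-aldol of the metal aldolate, enolisation or reduction may win). The fallback sets out from 13 and returns at 15. The free C6 hydroxyl is first capped with TESOTf/2,6-lutidine to give the C6 triethylsilyl ether F1, so no alkoxide is available for retro-aldol. i-PrLi/CeCl3 at −78 °C then adds opposite the side chain to give the bis-silylated tertiary alcohol F2. The TBAF treatment of step 7 removes both silyl groups and the route is rejoined at triol 15.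

Step 14 (the union: chelation through a free tertiary hydroxyl, a neopentyl-type aldehyde, and two new stereocentres under substrate control). The fallback sets out from 16 and returns at 27, replacing substrate control by reagent control. The lithiated ether 19 is trapped with B(OiPr)3 to give the diisopropyl (Z)-γ-silyloxyallylboronate F3, which is transesterified with (R,R)-diisopropyl tartrate to the tartrate allylboronate F4. Allylboration of 16 (toluene, 4 Å MS, −78 °C) then proceeds through a closed chair transition state, in which the tartrate directs Si-face attack (6R) and the Z geometry gives the 6,7-syn relationship, delivering 27 directly.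

Step 15 (RCM to a trisubstituted alkene next to a bulky allylic OTBS, in a trans-fused ring, with free hydroxyls that can chelate ruthenium). The fallback sets out from 27 and returns at 30, changing the order of events. 27 is acylated first with 26 (DMAP, Et3N) to give the acyclic diene ester F5, whose RCM is not burdened by the free secondary hydroxyl and gives the bicyclic alkene ester F6. Epoxidation of F6 with mCPBA/NaHCO3 then relies on steric approach control (peracid opposite the C7-OTBS and the C1 methyl) and gives 30.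

**Further compounds**

F1 | step 6 | (2S,3R)-2-[(1R)-2-(tert-butyldimethylsilyloxy)-1-(triethylsilyloxy)propyl]-3-methyl-3-(prop-2-en-1-yl)cyclopentan-1-one | O=C1CC[C@](C)(CC=C)[C@H]1[C@@H](O[Si](CC)(CC)CC)C(C)O[Si](C)(C)C(C)(C)C
F2 | step 6 | (1R,2S,3R)-2-[(1R)-2-(tert-butyldimethylsilyloxy)-1-(triethylsilyloxy)propyl]-3-methyl-1-(propan-2-yl)-3-(prop-2-en-1-yl)cyclopentan-1-ol | CC(C)[C@]1(O)CC[C@](C)(CC=C)[C@H]1[C@@H](O[Si](CC)(CC)CC)C(C)O[Si](C)(C)C(C)(C)C
F3 | step 14 | dipropan-2-yl (Z)-[3-(tert-butyldimethylsilyloxy)-2-methylprop-2-en-1-yl]boronate | CC(C)OB(OC(C)C)C/C(C)=C\O[Si](C)(C)C(C)(C)C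
F4 | step 14 | dipropan-2-yl (4R,5R)-2-[(Z)-3-(tert-butyldimethylsilyloxy)-2-methylprop-2-en-1-yl]-1,3,2-dioxaborolane-4,5-dicarboxylate | CC(C)OC(=O)[C@@H]1OB(C/C(C)=C\O[Si](C)(C)C(C)(C)C)O[C@H]1C(=O)OC(C)C
F5 | step 15 | (1R,2R)-2-(tert-butyldimethylsilyloxy)-1-[(1S,2R,5R)-2-hydroxy-5-methyl-2-(propan-2-yl)-5-(prop-2-en-1-yl)cyclopentyl]-3-methylbut-3-en-1-yl 4-[(tert-butyldimethylsilyl)oxy]benzoate | CC(C)[C@]1(O)CC[C@](C)(CC=C)[C@H]1[C@@H](OC(=O)c2ccc(O[Si](C)(C)C(C)(C)C)cc2)[C@H](O[Si](C)(C)C(C)(C)C)C(C)=C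
F6 | step 15 | (1R,4R,5S,6R,7R)-7-(tert-butyldimethylsilyloxy)-4-hydroxydauc-8-en-6-yl 4-[(tert-butyldimethylsilyl)oxy]benzoate | CC(C)[C@]1(O)CC[C@]2(C)CC=C(C)[C@@H](O[Si](C)(C)C(C)(C)C)[C@H](OC(=O)c3ccc(O[Si](C)(C)C(C)(C)C)cc3)[C@H]21
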